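**Strategy.** The cyclohexene ring of the hydrindadiene (indene numbering; alkene C6=C7 between quaternary C5 and ring-fusion C7a) is a Diels–Alder retron, and its diene is cut again at its central bond. In the key step a Negishi coupling joins a dienylzinc to an (E)-alkenyl iodide to make the C6–C7 bond; the tetraene so formed cyclises in the same flask by an intramolecular Diels–Alder reaction that makes the ring-fusion bond C3a–C7a (and C4–C5), turns C6–C7 into the ring alkene, closes both rings and sets C3a, C4, C5 and C7a from the lone C1 stereocentre. The precursor is acyclic; its (Z)-alkene becomes the cyclopentene C2=C3.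

Key step: step 11

Remark (assumption): the acid is carried as its methyl ester through the organozinc step and freed last; the α-ethyl Still–Gennari phosphonate 2 is treated as not purchasable and is made in step 1.

Step 1
Reactants: 1 methyl 2-[bis(2,2,2-trifluoroethoxy)phosphoryl]acetate
Product: 2 methyl 2-[bis(2,2,2-trifluoroethoxy)phosphoryl]butanoate (racemic)
Conditions: NaH, THF, 0 °C; EtI, 0 °C to rt
Reagents that add atoms: iodoethane, CCI
Why: SN2 C-alkylation of the sodium phosphonoacetate enolate should give the α-ethyl Z-selective olefination reagent, whose stereocentre is lost again in step 5.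

Step 2
Reactants: 3 (E)-but-2-en-1-ol
Product: 4 [(2S,3S)-3-methyloxiran-2-yl]methanol
Conditions: Ti(OiPr)4 (cat.), L-(+)-diisopropyl tartrate (cat.), t-BuOOH, 4 Å MS, CH2Cl2, −20 °C
Reagents that add atoms: tert-butyl hydroperoxide, CC(C)(C)OO
Why: Sharpless asymmetric epoxidation, in which the titanium L-(+)-tartrate complex should deliver oxygen to one face of the (E)-allylic alcohol and so set both epoxide carbons as (2S,3S).

Step 3
Reactants: 4 [(2S,3S)-3-methyloxiran-2-yl]methanol; 5 but-1-yne
Product: 7 (2R,3S)-3-methylhept-4-yne-1,2-diol, via but-1-ynyl(diethyl)alane 6 (not isolated)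
Conditions: 5, n-BuLi, toluene, −78 to 0 °C; Et2AlCl, 0 °C; then 4, 0 °C to rt; aq. potassium sodium tartrate
Reagents that add atoms: none
Why: Regioselective epoxide opening by an alkynylalane, in which the aluminium alkoxide of the epoxy alcohol should direct the alkynyl group to C3 with inversion (anti SN2 opening) and so fix the methyl-bearing propargylic stereocentre.

Step 4
Reactants: 7 (2R,3S)-3-methylhept-4-yne-1,2-diol
Product: 8 (S)-2-methylhex-3-ynal (kept cold in solution and used at once)
Conditions: NaIO4, CH2Cl2/aq. pH 7 buffer, 0 °C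
Reagents that add atoms: none
Why: Periodate glycol cleavage under neutral conditions should remove C1 as formaldehyde and unveil the α-stereogenic aldehyde without touching its configuration.

Step 5
Reactants: 8 (S)-2-methylhex-3-ynal; 2 methyl 2-[bis(2,2,2-trifluoroethoxy)phosphoryl]butanoate
Product: 9 methyl (2Z,4R)-2-ethyl-4-methyloct-2-en-5-ynoate
Conditions: 2, KN(SiMe3)2, 18-crown-6, THF, −78 °C; then 8, −78 °C
Reagents that add atoms: none
Why: Still–Gennari (Z-selective Horner–Wadsworth–Emmons) olefination, in which fast irreversible elimination from the trifluoroethyl phosphonate adduct at −78 °C should give the (Z)-trisubstituted enoate before the aldehyde can enolise; this alkene later holds the two chain ends cis for five-ring closure.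

Step 6
Reactants: 9 methyl (2Z,4R)-2-ethyl-4-methyloct-2-en-5-ynoate
Product: 10 (2Z,4R)-2-ethyl-4-methyloct-2-en-5-yn-1-ol
Conditions: i-Bu2AlH, CH2Cl2, −78 °C; aq. potassium sodium tartrate
Reagents that add atoms: none
Why: 1,2-Reduction of the enoate by the aluminium hydride at low temperature should give the allylic alcohol and leave the (Z)-alkene, the alkyne and the stereocentre untouched.

Step 7
Reactants: 10 (2Z,4R)-2-ethyl-4-methyloct-2-en-5-yn-1-ol
Product: 12 (2Z,4R,5E)-2-ethyl-6-iodo-4-methylocta-2,5-dien-1-ol, via alkenylzirconocene alkoxide 11 (not isolated)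
Conditions: Cp2Zr(H)Cl (2.5 equiv), THF, rt to 40 °C; I2, 0 °C
Reagents that add atoms: iodine, II
Why: Hydrozirconation–iodination, in which the hydroxyl is first capped as its zirconium alkoxide, syn addition of Zr–H to the alkyne is equilibrated by the excess hydride so that zirconium sits on the carbon remote from the branched centre, and iodinolysis with retention should give the (E)-iodoalkene.

Step 8
Reactants: 12 (2Z,4R,5E)-2-ethyl-6-iodo-4-methylocta-2,5-dien-1-ol
Product: 14 methyl (2E,4Z,6R,7E)-4-ethyl-8-iodo-2,6-dimethyldeca-2,4,7-trienoate, via (Z)-enal 13 (not isolated)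
Conditions: MnO2, Ph3P=C(Me)CO2Me, CH2Cl2, rt to 40 °C
Reagents that add atoms: methyl 2-(triphenylphosphoranylidene)propanoate, COC(=O)C(C)=P(c1ccccc1)(c1ccccc1)c1ccccc1
Why: Tandem allylic oxidation–Wittig olefination, in which MnO2 oxidises only the allylic alcohol and the stabilised ylide should trap the (Z)-enal as it forms, before it can isomerise, to give the new (2E)-alkene.

Step 9
Reactants: 15 (E)-3-phenylprop-2-enal
Product: 16 [(E)-but-1-en-3-yn-1-yl]benzene
Conditions: Me3SiCHN2, n-BuLi, THF, −78 °C; 15, −78 °C to rt
Reagents that add atoms: trimethylsilyldiazomethane, C[Si](C)(C)C=[N+]=[N-]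
Why: Colvin rearrangement (addition of the lithiated silyldiazomethane, Peterson-type elimination, 1,2-hydrogen shift of the alkylidene carbene) should turn the enal into the terminal enyne in an alcohol-free medium, so that no conjugate addition interferes.

Step 10
Reactants: 16 [(E)-but-1-en-3-yn-1-yl]benzene
Product: 18 [(1E,3E)-3-ethyl-4-iodobuta-1,3-dien-1-yl]benzene, via dienylcopper 17 (not isolated)
Conditions: EtMgBr, CuBr·SMe2, Et2O/Me2S, −45 °C; 16, −25 °C; I2, −40 to 0 °C
Reagents that add atoms: ethylmagnesium bromide, CC[Mg]Br; iodine, II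
Why: Normant carbocupration, in which syn addition of ethylcopper to the terminal alkyne puts ethyl on the internal carbon and copper on the terminus, and iodinolysis with retention should give the dienyl iodide with iodine cis to ethyl.

Step 11
Reactants: 18 [(1E,3E)-3-ethyl-4-iodobuta-1,3-dien-1-yl]benzene; 14 methyl (2E,4Z,6R,7E)-4-ethyl-8-iodo-2,6-dimethyldeca-2,4,7-trienoate
Product: 22 methyl (1R,3aR,4R,5S,7aS)-3,5,7-triethyl-1,4-dimethyl-5-[(E)-2-phenylethenyl]-3a,4,5,7a-tetrahydro-1H-indene-4-carboxylate, via dienyllithium 19 (not isolated), via dienylzinc chloride 20 (not isolated), via tetraene ester 21 (not isolated)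
Conditions: 18, t-BuLi (2 equiv), Et2O, −78 °C; ZnCl2, THF, −78 to 0 °C; 14, Pd(PPh3)4 (cat.), THF, rt; then toluene, 90 °C
Reagents that add atoms: none
Why: Iodine–lithium exchange on 18 and transmetalation give 20, which couples with the (E)-alkenyl iodide 14 at zerovalent palladium (oxidative addition, transmetalation, reductive elimination, each with retention; Negishi coupling) to form the C6–C7 bond (indene numbering of the product) as the central bond of an (E,E)-diene, and on warming tetraene 21 undergoes a concerted suprafacial [4+2] cycloaddition between this diene and its α-methyl enoate (type 1 intramolecular Diels–Alder reaction of a 1,3,6,8-nonatetraene) that turns C6–C7 into the ring alkene and forms C3a–C7a and C4–C5. The closest known reaction types are one-pot cross-coupling/intramolecular Diels–Alder cascades and the thermal cyclisations of linear polyenes to related hydrindene polyketide acids. The cyclohexene closes as the [4+2] ring through a boat-like transition state, and the cyclopentene closes as the tether ring when C3a–C7a forms, the (Z)-alkene C2=C3 of the three-atom tether already holding C3a and C1 cis and being twisted out of conjugation with the dienophile so that the enoate keeps its activation. C5 and C4 follow from alkene geometry (styryl outside on the (E)-diene terminus, C4 methyl cis to C3 on the (E)-enoate), the trans ring fusion C3a/C7a follows from the ester-endo, tether-exo arrangement, and the absolute sense of all four new centres follows from C1, whose hydrogen eclipses the diene toward the C7 ethyl group (A(1,3) strain) so that the tether reaches the diene face anti to the C1 methyl group. The step needs the ester-endo mode to win over the tether-endo mode that would give the cis-fused isomer; the C3 ethyl group, which in the tether-endo mode would be pushed under the diene against its C7 ethyl group, and the endo preference of the ester, helped by the zinc halides left in the flask, should secure this. Chemoselectivity rests on the inertness of alkenylzinc halides toward the enoate ester.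

Step 12
Reactants: 22 methyl (1R,3aR,4R,5S,7aS)-3,5,7-triethyl-1,4-dimethyl-5-[(E)-2-phenylethenyl]-3a,4,5,7a-tetrahydro-1H-indene-4-carboxylate
Product: 23 spiculoic acid B, (1R,3aR,4R,5S,7aS)-3,5,7-triethyl-1,4-dimethyl-5-[(E)-2-phenylethenyl]-3a,4,5,7a-tetrahydro-1H-indene-4-carboxylic acid
Conditions: NaSEt, DMF, 90 °C; aq. HCl
Reagents that add atoms: none
Why: SN2 dealkylation of the methyl ester by thiolate at the methyl carbon should free the acid although the carbonyl, flanked by two quaternary carbons, is shielded from hydroxide.

**Compound list**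

1 | methyl 2-[bis(2,2,2-trifluoroethoxy)phosphoryl]acetate | COC(=O)CP(=O)(OCC(F)(F)F)OCC(F)(F)F | starting material
2 | methyl 2-[bis(2,2,2-trifluoroethoxy)phosphoryl]butanoate (racemic) | CCC(C(=O)OC)P(=O)(OCC(F)(F)F)OCC(F)(F)F | intermediate
3 | (E)-but-2-en-1-ol | C/C=C/CO | starting material
4 | [(2S,3S)-3-methyloxiran-2-yl]methanol | OC[C@H]1[C@H](C)O1 | intermediate
5 | but-1-yne | CCC#C | starting material
6 | but-1-ynyl(diethyl)alane | CCC#C[Al](CC)CC | intermediate (not isolated)
7 | (2R,3S)-3-methylhept-4-yne-1,2-diol | OC[C@H](O)[C@@H](C)C#CCC | intermediate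
8 | (S)-2-methylhex-3-ynal | O=C[C@@H](C)C#CCC | intermediate
9 | methyl (2Z,4R)-2-ethyl-4-methyloct-2-en-5-ynoate | COC(=O)/C(CC)=C\[C@@H](C)C#CCC | intermediate
10 | (2Z,4R)-2-ethyl-4-methyloct-2-en-5-yn-1-ol | OC/C(CC)=C\[C@@H](C)C#CCC | intermediate
11 | chlorozirconocene alkoxide of the (E)-alkenyl(chloro)zirconocene from 10 | Cl[Zr](C1C=CC=C1)(C1C=CC=C1)OC/C(CC)=C\[C@@H](C)/C=C(/[Zr](Cl)(C1C=CC=C1)C1C=CC=C1)CC | intermediate (not isolated)
12 | (2Z,4R,5E)-2-ethyl-6-iodo-4-methylocta-2,5-dien-1-ol | OC/C(CC)=C\[C@@H](C)/C=C(/I)CC | intermediate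
13 | (2Z,4R,5E)-2-ethyl-6-iodo-4-methylocta-2,5-dienal | O=C/C(CC)=C\[C@@H](C)/C=C(/I)CC | intermediate (not isolated)
14 | methyl (2E,4Z,6R,7E)-4-ethyl-8-iodo-2,6-dimethyldeca-2,4,7-trienoate | COC(=O)/C(C)=C/C(CC)=C\[C@@H](C)/C=C(/I)CC | intermediate
15 | (E)-3-phenylprop-2-enal (cinnamaldehyde) | O=C/C=C/c1ccccc1 | starting material
16 | [(E)-but-1-en-3-yn-1-yl]benzene | C#C/C=C/c1ccccc1 | intermediate
17 | [(1E,3E)-2-ethyl-4-phenylbuta-1,3-dien-1-yl]copper (MgBr2 complex) | [Cu]/C=C(CC)/C=C/c1ccccc1 | intermediate (not isolated)
18 | [(1E,3E)-3-ethyl-4-iodobuta-1,3-dien-1-yl]benzene | I/C=C(CC)/C=C/c1ccccc1 | intermediate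
19 | [(1E,3E)-2-ethyl-4-phenylbuta-1,3-dien-1-yl]lithium | [Li]/C=C(CC)/C=C/c1ccccc1 | intermediate (not isolated)
20 | chloro[(1E,3E)-2-ethyl-4-phenylbuta-1,3-dien-1-yl]zinc | Cl[Zn]/C=C(CC)/C=C/c1ccccc1 | intermediate (not isolated)
21 | methyl (2E,4Z,6S,7E,9E,11E)-4,8,10-triethyl-2,6-dimethyl-12-phenyldodeca-2,4,7,9,11-pentaenoate | COC(=O)/C(C)=C/C(CC)=C\[C@@H](C)/C=C(CC)/C=C(CC)/C=C/c1ccccc1 | intermediate (not isolated)
22 | methyl (1R,3aR,4R,5S,7aS)-3,5,7-triethyl-1,4-dimethyl-5-[(E)-2-phenylethenyl]-3a,4,5,7a-tetrahydro-1H-indene-4-carboxylate | CCC1=C[C@@](/C=C/c2ccccc2)(CC)[C@](C)(C(=O)OC)[C@H]2C(CC)=C[C@@H](C)[C@H]12 | intermediate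
23 | spiculoic acid B | CCC1=C[C@@](/C=C/c2ccccc2)(CC)[C@](C)(C(=O)O)[C@H]2C(CC)=C[C@@H](C)[C@H]12 | target

**Count.** Total steps: 12. Longest linear sequence: 9 steps (steps 2 to 8, then 11 and 12).

**Steps most likely to fail**

Step 11. The coupling of the two hindered alkenyl partners may stall or give homocoupling. Under purely thermal conditions the cycloaddition may also run partly through the tether-endo mode (cis ring fusion), or be overtaken by a [1,5]-hydrogen shift in the (Z)-dienoate. The fallback sets out from 18 and 14. Iodide 18 is converted (t-BuLi, then Bu3SnCl) into tributyl[(1E,3E)-2-ethyl-4-phenylbuta-1,3-dien-1-yl]stannane F1. F1 is joined to 14 by a palladium-free Stille–Liebeskind coupling with monovalent copper thiophene-2-carboxylate, Cu(O2CC4H3S), in NMP at 0 to 25 °C. Tetraene 21 then forms at a temperature at which it should not cyclise. After a solvent switch it is closed with Me2AlCl in CH2Cl2 at −40 to 0 °C, where the aluminium-bound ester should enforce the endo mode. The route is rejoined at 22.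

Step 7. Zirconium may end up in part on the alkyne carbon next to the stereocentre, or material may be lost through the zirconium alkoxide. The fallback sets out from 10. Palladium-catalysed syn-hydrostannation (Bu3SnH, PdCl2(PPh3)2, THF), whose regiochemistry is fixed kinetically by the branched propargylic carbon and not by equilibration, should give (2Z,4R,5E)-2-ethyl-4-methyl-6-(tributylstannyl)octa-2,5-dien-1-ol F2. Iododestannylation (I2, CH2Cl2, 0 °C) rejoins the route at 12.

Step 10. The ethylcopper reagent may deprotonate the terminal alkyne or add across the conjugated enyne in another sense, instead of the clean syn carbocupration. The fallback sets out from 16 and reverses the polarity of the ethyl group. Copper-catalysed alkylboration (B2pin2, EtI, CuCl (cat.), Xantphos, NaOt-Bu, THF) adds boron to the terminus and ethyl to the internal carbon in a syn sense, to give 2-[(1E,3E)-2-ethyl-4-phenylbuta-1,3-dien-1-yl]-4,4,5,5-tetramethyl-1,3,2-dioxaborolane F3. Iododeboronation with retention (I2, aq. NaOH, THF) rejoins the route at 18.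

**Further compounds**

F1 | step 11 | tributyl[(1E,3E)-2-ethyl-4-phenylbuta-1,3-dien-1-yl]stannane | CCCC[Sn](CCCC)(CCCC)/C=C(CC)/C=C/c1ccccc1
F2 | step 7 | (2Z,4R,5E)-2-ethyl-4-methyl-6-(tributylstannyl)octa-2,5-dien-1-ol | OC/C(CC)=C\[C@@H](C)/C=C(/[Sn](CCCC)(CCCC)CCCC)CC
F3 | step 10 | 2-[(1E,3E)-2-ethyl-4-phenylbuta-1,3-dien-1-yl]-4,4,5,5-tetramethyl-1,3,2-dioxaborolane | CC1(C)OB(/C=C(CC)/C=C/c2ccccc2)OC1(C)C
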